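**Strategy**

The 3-(hydroxymethyl)-5-ylidenefuran-2(5H)-one ring is cut at O1–C5 and C3=C4. O1, C2, C3 and the CH2O carbon are then an α-keto acid (O-silyl hydroxypyruvic acid), while C4, C5 and the exocyclic C5=C alkene are an allenyltriphenylphosphonium salt that carries the whole furanoterpenoid chain. In one operation the carboxylate adds to the central allene carbon (O1–C5) anti to the chain, so that the untouched allene π bond becomes the (E)-exocyclic alkene, and the ylide so formed closes on the keto group by intramolecular Wittig reaction (C3=C4), extruding Ph3P=O. The precursor, a propargylic phosphonium salt, is built from neryl acetate.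

Key step: step 15

Remark: the target SMILES is read as R at the methyl-bearing stereocentre, E and Z at the two chain alkenes (furan end first), and E at the exocyclic alkene (chain syn to ring C4–H, anti to O1). This is the less stable ylidene geometry, so it is set kinetically in the last bond-forming step and only a buffered desilylation follows.

**Route**

Step 1
Reactants: 1 neryl acetate [(2Z)-3,7-dimethylocta-2,6-dien-1-yl acetate]
Product: 2 (2Z,6E)-8-hydroxy-3,7-dimethylocta-2,6-dien-1-yl acetate
Conditions: SeO2 (cat.), t-BuOOH, salicylic acid (cat.), CH2Cl2, 0 °C → rt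
Reagents that add atoms: tert-butyl hydroperoxide CC(C)(C)OO
Why: Sharpless SeO2/t-BuOOH allylic oxidation (ene reaction, then [2,3]-shift) should hydroxylate the (E)-methyl of the electron-rich terminal alkene, the 2,3-alkene being deactivated by the allylic acetate.

Step 2
Reactants: 2 (2Z,6E)-8-hydroxy-3,7-dimethylocta-2,6-dien-1-yl acetate
Product: 4 (2Z,7R)-3,7-dimethyloct-2-ene-1,8-diol, via saturated hydroxy acetate 3 (not isolated)
Conditions: Ru(OAc)2[(R)-BINAP] (1 mol%), H2 (50 atm), MeOH, rt; vent, pass through a silica pad; K2CO3 (cat.), MeOH, rt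
Reagents that add atoms: none
Why: Noyori hydroxyl-directed Ru–BINAP asymmetric hydrogenation should reduce only the alkene of the free allylic alcohol and set C7 as R by catalyst control (ligand antipode chosen from the geraniol/nerol facial model), after which base-catalysed methanolysis removes the acetate.

Step 3
Reactants: 4 (2Z,7R)-3,7-dimethyloct-2-ene-1,8-diol
Product: 5 (2R,6Z)-8-chloro-2,6-dimethyloct-6-en-1-ol
Conditions: NCS (1.1 equiv), Me2S (1.2 equiv), CH2Cl2, −40 → 0 °C
Reagents that add atoms: N-chlorosuccinimide O=C1CCC(=O)N1Cl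
Why: Corey–Kim chlorination should convert only the allylic alkoxysulfonium ion to the chloride by SN2 displacement (Z-alkene retained), the saturated alkoxysulfonium ion reverting to the alcohol on work-up.

Step 4
Reactants: 5 (2R,6Z)-8-chloro-2,6-dimethyloct-6-en-1-ol; 6 1-(trimethylsilyl)propyne
Product: 8 (2R,6Z)-2,6-dimethylundec-6-en-10-yn-1-ol, via silylated enynol 7 (not isolated)
Conditions: 6, n-BuLi, THF, −78 → −20 °C (2.5 equiv of the lithium reagent); 5, −78 → 0 °C; then MeOH, K2CO3, rt
Reagents that add atoms: none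
Why: SN2 alkylation of the primary allylic chloride by lithiated 1-silylpropyne (the silyl group steers propargyl over allenyl attack) followed by base-mediated protodesilylation should give the skipped enyne with the Z-alkene intact.

Step 5
Reactants: 8 (2R,6Z)-2,6-dimethylundec-6-en-10-yn-1-ol
Product: 10 (2R,6Z,10E)-11-iodo-2,6,10-trimethylundeca-6,10-dien-1-ol, via alkenylalane 9 (not isolated)
Conditions: Me3Al (3.5 equiv), Cp2ZrCl2 (0.25 equiv), CH2Cl2, 0 °C → rt; then I2, THF, −30 → 0 °C
Reagents that add atoms: trimethylaluminium C[Al](C)C; iodine II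
Why: Negishi Zr-catalysed methylalumination is a syn addition with methyl to the internal carbon, so iodinolysis with retention should give the (E)-2-methylalkenyl iodide; the hydroxyl is carried as its aluminium alkoxide.

Step 6
Reactants: 11 furan-3-carbaldehyde
Product: 12 3-vinylfuran
Conditions: Ph3PCH3Br, KOt-Bu, THF, 0 °C → rt; co-distilled and used as a THF solution
Reagents that add atoms: methyltriphenylphosphonium bromide C[P+](c1ccccc1)(c1ccccc1)c1ccccc1.[Br-]
Why: Wittig methylenation of the aldehyde.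

Step 7
Reactants: 12 3-vinylfuran; 10 (2R,6Z,10E)-11-iodo-2,6,10-trimethylundeca-6,10-dien-1-ol
Product: 14 (2R,6Z,10E)-13-(furan-3-yl)-2,6,10-trimethyltrideca-6,10-dien-1-ol, via furylethylborane 13 (not isolated)
Conditions: 12, 9-BBN, THF, 0 °C → rt; then 10, PdCl2(dppf) (5 mol%), AsPh3, Cs2CO3, DMF/THF/H2O, rt
Reagents that add atoms: none
Why: anti-Markovnikov hydroboration of the vinyl group and B-alkyl Suzuki–Miyaura coupling with retention of the alkenyl iodide geometry should complete the (E)-trisubstituted alkene and the carbon chain.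

Step 8
Reactants: 14 (2R,6Z,10E)-13-(furan-3-yl)-2,6,10-trimethyltrideca-6,10-dien-1-ol
Product: 15 (2R,6Z,10E)-13-(furan-3-yl)-2,6,10-trimethyltrideca-6,10-dienal
Conditions: Dess–Martin periodinane, NaHCO3, CH2Cl2, 0 °C → rt; used at once
Reagents that add atoms: none
Why: buffered Dess–Martin oxidation should give the α-methyl aldehyde without epimerisation and without touching the furan.

Step 9
Reactants: 15 (2R,6Z,10E)-13-(furan-3-yl)-2,6,10-trimethyltrideca-6,10-dienal
Product: 16 3-[(3E,7Z,12R)-4,8,12-trimethyltetradeca-3,7-dien-13-yn-1-yl]furan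
Conditions: dimethyl (1-diazo-2-oxopropyl)phosphonate, K2CO3, MeOH, 0 °C → rt
Reagents that add atoms: dimethyl (1-diazo-2-oxopropyl)phosphonate COP(=O)(OC)C(=[N+]=[N-])C(C)=O
Why: Ohira–Bestmann (Seyferth–Gilbert) homologation should give the terminal alkyne under conditions mild enough to preserve the adjacent stereocentre.

Step 10
Reactants: 16 3-[(3E,7Z,12R)-4,8,12-trimethyltetradeca-3,7-dien-13-yn-1-yl]furan
Product: 18 (4R,8Z,12E)-15-(furan-3-yl)-4,8,12-trimethylpentadeca-8,12-dien-2-yn-1-ol, via lithium acetylide 17 (not isolated)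
Conditions: n-BuLi (1.05 equiv), THF, −78 °C; (CH2O)n, −78 °C → rt
Reagents that add atoms: formaldehyde (as paraformaldehyde) C=O
Why: the alkyne C–H is deprotonated far faster than the furan, and addition of the acetylide to formaldehyde gives the propargylic alcohol.

Step 11
Reactants: 18 (4R,8Z,12E)-15-(furan-3-yl)-4,8,12-trimethylpentadeca-8,12-dien-2-yn-1-ol
Product: 20 [(4R,8Z,12E)-15-(furan-3-yl)-4,8,12-trimethylpentadeca-8,12-dien-2-yn-1-yl]triphenylphosphonium bromide, via propargylic bromide 19 (not isolated)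
Conditions: CBr4 (1.2 equiv), PPh3 (1.25 equiv), CH2Cl2, 0 °C; then PPh3 (1.5 equiv), MeCN, rt → 40 °C
Reagents that add atoms: carbon tetrabromide BrC(Br)(Br)Br; triphenylphosphine c1ccc(cc1)P(c1ccccc1)c1ccccc1
Why: Appel bromination followed by SN2 quaternisation of PPh3 at the unhindered primary propargylic carbon should place phosphorus on the future C4.

Step 12
Reactants: 21 methyl 2-(hydroxymethyl)acrylate
Product: 22 methyl 2-{[(tert-butyldimethylsilyl)oxy]methyl}prop-2-enoate
Conditions: TBSCl, imidazole, CH2Cl2, 0 °C → rt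
Reagents that add atoms: tert-butyldimethylsilyl chloride CC(C)(C)[Si](C)(C)Cl
Why: standard silylation of the primary alcohol.

Step 13
Reactants: 22 methyl 2-{[(tert-butyldimethylsilyl)oxy]methyl}prop-2-enoate
Product: 24 methyl 3-[(tert-butyldimethylsilyl)oxy]-2-oxopropanoate, via ozonide 23 (not isolated)
Conditions: O3, CH2Cl2, −78 °C; Me2S, −78 °C → rt
Reagents that add atoms: ozone [O-][O+]=O
Why: ozonolysis of the 1,1-disubstituted acrylate alkene with reductive work-up gives the α-keto ester.

Step 14
Reactants: 24 methyl 3-[(tert-butyldimethylsilyl)oxy]-2-oxopropanoate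
Product: 25 3-[(tert-butyldimethylsilyl)oxy]-2-oxopropanoic acid
Conditions: LiOH (1.05 equiv), THF/H2O, 0 °C; cold 1 M HCl to pH 3, extract; used at once
Reagents that add atoms: lithium hydroxide [Li+].[OH-]
Why: α-keto esters saponify rapidly at 0 °C with one equivalent of hydroxide, and the primary TBS ether should survive the brief cold acidification.

Step 15
Reactants: 20 [(4R,8Z,12E)-15-(furan-3-yl)-4,8,12-trimethylpentadeca-8,12-dien-2-yn-1-yl]triphenylphosphonium bromide; 25 3-[(tert-butyldimethylsilyl)oxy]-2-oxopropanoic acid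
Product: 28 (5E)-3-{[(tert-butyldimethylsilyl)oxy]methyl}-5-[(2R,6Z,10E)-13-(furan-3-yl)-2,6,10-trimethyltrideca-6,10-dien-1-ylidene]furan-2(5H)-one, via allenylphosphonium bromide 26 (not isolated), via acyloxyallylidene phosphorane 27 (not isolated)
Conditions: 25 (1.3 equiv), i-Pr2NEt (1.5 equiv, slow addition), CH2Cl2, −20 °C → rt, dark
Reagents that add atoms: none
Why: Proposed new method: amine-mediated 1,3-prototropy converts the alk-2-ynylphosphonium salt into allenylphosphonium salt 26, whose central carbon (future C5) is the β-position of a vinylphosphonium Michael acceptor; the α-keto carboxylate adds there (O1–C5) to give ylide 27, which undergoes intramolecular Wittig olefination with the adjacent, highly electrophilic ketone (C3=C4) and expels Ph3P=O. The closest known reaction type is the Schweizer annulation (conjugate addition of an oxygen nucleophile to a vinyl- or allenylphosphonium salt followed by intramolecular Wittig reaction, as in the 2,5-dihydrofuran synthesis from α-hydroxy ketone alkoxides); a carboxylate donor with an α-keto acceptor on an allenyl salt is the untested element. The butenolide closes in a five-membered, formally 5-exo-trig attack of the ylide carbon on the ketone followed by oxaphosphetane collapse, and the ring enforces the cis relationship of C2 and C5 across C3=C4. No stereocentre is created, and the methyl-bearing stereocentre is not part of the reacting π system and should be untouched under the weakly basic conditions. The step needs E selectivity at the exocyclic alkene: the carboxylate must enter the π*(C=C–P+) lobe at the central allene carbon in the plane of the remote CH(R) terminus, where the branched chain blocks one side, so O1 ends anti to the chain and the chain syn to C4–H for either allene diastereomer. It also needs the carboxylate to add before the salt isomerises further to the alk-1-ynyl isomer, which an excess of carboxylate and slow addition of the hindered amine at low temperature are meant to secure.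

Step 16
Reactants: 28 (5E)-3-{[(tert-butyldimethylsilyl)oxy]methyl}-5-[(2R,6Z,10E)-13-(furan-3-yl)-2,6,10-trimethyltrideca-6,10-dien-1-ylidene]furan-2(5H)-one
Product: 29 (5E)-5-[(2R,6Z,10E)-13-(furan-3-yl)-2,6,10-trimethyltrideca-6,10-dien-1-ylidene]-3-(hydroxymethyl)furan-2(5H)-one
Conditions: HF·pyridine, pyridine/THF, 0 °C → rt, dark
Reagents that add atoms: none
Why: buffered fluoride desilylation should cleave the primary TBS ether without opening the enol lactone, isomerising the (E)-ylidene or affecting the furan.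

**Compound list**

1 | neryl acetate, (2Z)-3,7-dimethylocta-2,6-dien-1-yl acetate | CC(=O)OC/C=C(C)\CCC=C(C)C | starting material
2 | (2Z,6E)-8-hydroxy-3,7-dimethylocta-2,6-dien-1-yl acetate | CC(=O)OC/C=C(C)\CC/C=C(\C)CO | intermediate
3 | (2Z,7R)-8-hydroxy-3,7-dimethyloct-2-en-1-yl acetate (not isolated) | CC(=O)OC/C=C(C)\CCC[C@@H](C)CO | intermediate
4 | (2Z,7R)-3,7-dimethyloct-2-ene-1,8-diol | OC/C=C(C)\CCC[C@@H](C)CO | intermediate
5 | (2R,6Z)-8-chloro-2,6-dimethyloct-6-en-1-ol | ClC/C=C(C)\CCC[C@@H](C)CO | intermediate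
6 | 1-(trimethylsilyl)propyne | CC#C[Si](C)(C)C | starting material
7 | (2R,6Z)-2,6-dimethyl-11-(trimethylsilyl)undec-6-en-10-yn-1-ol (not isolated) | C[Si](C)(C)C#CCC/C=C(C)\CCC[C@@H](C)CO | intermediate
8 | (2R,6Z)-2,6-dimethylundec-6-en-10-yn-1-ol | C#CCC/C=C(C)\CCC[C@@H](C)CO | intermediate
9 | (E)-alkenyl(dimethyl)alane of 8, as its O-dimethylaluminium alkoxide (not isolated) | C[Al](C)/C=C(\C)CC/C=C(C)\CCC[C@@H](C)CO[Al](C)C | intermediate
10 | (2R,6Z,10E)-11-iodo-2,6,10-trimethylundeca-6,10-dien-1-ol | I/C=C(\C)CC/C=C(C)\CCC[C@@H](C)CO | intermediate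
11 | furan-3-carbaldehyde | O=Cc1ccoc1 | starting material
12 | 3-vinylfuran | C=Cc1ccoc1 | intermediate
13 | 9-[2-(furan-3-yl)ethyl]-9-borabicyclo[3.3.1]nonane (not isolated) | C(Cc1ccoc1)B1C2CCCC1CCC2 | intermediate
14 | (2R,6Z,10E)-13-(furan-3-yl)-2,6,10-trimethyltrideca-6,10-dien-1-ol | C/C(=C/CC/C(C)=C/CCc1ccoc1)CCC[C@@H](C)CO | intermediate
15 | (2R,6Z,10E)-13-(furan-3-yl)-2,6,10-trimethyltrideca-6,10-dienal | C/C(=C/CC/C(C)=C/CCc1ccoc1)CCC[C@@H](C)C=O | intermediate
16 | 3-[(3E,7Z,12R)-4,8,12-trimethyltetradeca-3,7-dien-13-yn-1-yl]furan | C/C(=C/CC/C(C)=C/CCc1ccoc1)CCC[C@@H](C)C#C | intermediate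
17 | lithium acetylide of 16 (not isolated) | C/C(=C/CC/C(C)=C/CCc1ccoc1)CCC[C@@H](C)C#C[Li] | intermediate
18 | (4R,8Z,12E)-15-(furan-3-yl)-4,8,12-trimethylpentadeca-8,12-dien-2-yn-1-ol | C/C(=C/CC/C(C)=C/CCc1ccoc1)CCC[C@@H](C)C#CCO | intermediate
19 | 3-[(3E,7Z,12R)-15-bromo-4,8,12-trimethylpentadeca-3,7-dien-13-yn-1-yl]furan (not isolated) | C/C(=C/CC/C(C)=C/CCc1ccoc1)CCC[C@@H](C)C#CCBr | intermediate
20 | [(4R,8Z,12E)-15-(furan-3-yl)-4,8,12-trimethylpentadeca-8,12-dien-2-yn-1-yl]triphenylphosphonium bromide | C/C(=C/CC/C(C)=C/CCc1ccoc1)CCC[C@@H](C)C#CC[P+](c1ccccc1)(c1ccccc1)c1ccccc1.[Br-] | intermediate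
21 | methyl 2-(hydroxymethyl)acrylate | COC(=O)C(=C)CO | starting material
22 | methyl 2-{[(tert-butyldimethylsilyl)oxy]methyl}prop-2-enoate | COC(=O)C(=C)CO[Si](C)(C)C(C)(C)C | intermediate
23 | methyl 3-{[(tert-butyldimethylsilyl)oxy]methyl}-1,2,4-trioxolane-3-carboxylate (not isolated) | COC(=O)C1(CO[Si](C)(C)C(C)(C)C)OCOO1 | intermediate
24 | methyl 3-[(tert-butyldimethylsilyl)oxy]-2-oxopropanoate | COC(=O)C(=O)CO[Si](C)(C)C(C)(C)C | intermediate
25 | 3-[(tert-butyldimethylsilyl)oxy]-2-oxopropanoic acid | OC(=O)C(=O)CO[Si](C)(C)C(C)(C)C | intermediate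
26 | [(4R,8Z,12E)-15-(furan-3-yl)-4,8,12-trimethylpentadeca-1,2,8,12-tetraen-1-yl]triphenylphosphonium bromide, both allene diastereomers (not isolated) | C/C(=C/CC/C(C)=C/CCc1ccoc1)CCC[C@@H](C)C=C=C[P+](c1ccccc1)(c1ccccc1)c1ccccc1.[Br-] | intermediate
27 | (2E,4R,8Z,12E)-15-(furan-3-yl)-4,8,12-trimethyl-1-(triphenyl-λ5-phosphanylidene)pentadeca-2,8,12-trien-2-yl 3-[(tert-butyldimethylsilyl)oxy]-2-oxopropanoate (not isolated) | C/C(=C/CC/C(C)=C/CCc1ccoc1)CCC[C@@H](C)/C=C(OC(=O)C(=O)CO[Si](C)(C)C(C)(C)C)\C=P(c1ccccc1)(c1ccccc1)c1ccccc1 | intermediate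
28 | (5E)-3-{[(tert-butyldimethylsilyl)oxy]methyl}-5-[(2R,6Z,10E)-13-(furan-3-yl)-2,6,10-trimethyltrideca-6,10-dien-1-ylidene]furan-2(5H)-one | C/C(=C/CC/C(C)=C/CCc1ccoc1)CCC[C@@H](C)/C=C1\C=C(CO[Si](C)(C)C(C)(C)C)C(=O)O1 | intermediate
29 | (5E)-5-[(2R,6Z,10E)-13-(furan-3-yl)-2,6,10-trimethyltrideca-6,10-dien-1-ylidene]-3-(hydroxymethyl)furan-2(5H)-one | C/C(=C/CC/C(C)=C/CCc1ccoc1)CCC[C@@H](C)/C=C1\C=C(CO)C(=O)O1 | target

**Step count and risks**

Total step count: 16. Longest linear sequence: 12 steps (1–5, 7–11, 15, 16, from neryl acetate).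

Steps most likely to fail:

1. Step 15 (Proposed new method). The carboxylate may add too slowly relative to further prototropic isomerisation of the salt to the alk-1-ynyl isomer; its adduct reaches the ylide only by unselective γ-deprotonation, which would erode the exocyclic E geometry. Intermolecular Wittig reaction of the propargyl ylide with the keto group would drain material to an enyne. The fallback uses known reactions, makes the two ring bonds in separate steps, sets out from aldehyde 15 and returns at target 29. An (E)-selective bromo-Horner–Wadsworth–Emmons reaction with methyl bis(2,2,2-trifluoroethyl) bromophosphonoacetate (t-BuOK, 18-crown-6, −78 °C) would give methyl (2E)-2-bromoenoate F1, with the chain cis to the ester carbon. DIBAL-H reduction would give bromoallylic alcohol F2, and MnO2 oxidation (E)-2-bromoenal F3. Addition of [1-(methoxycarbonyl)vinyl]diisobutylalane (from methyl propiolate, DIBAL-H and NMO) would give Baylis–Hillman-type adduct F4, and LiOH the acid F5. Copper-catalysed intramolecular O-vinylation of the carboxylic acid by the vinyl bromide (CuI, trans-N,N′-dimethylcyclohexane-1,2-diamine, Cs2CO3), which proceeds with retention, would give α-methylene-β-hydroxy-(E)-ylidene lactone F6. Rhenium-oxo-catalysed (Ph3SiOReO3) 1,3-transposition of the allylic hydroxyl into conjugation would then give 29.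

2. Step 2. Enantioface discrimination may be poor for a 2-methyl-substituted allylic alcohol, and ruthenium-mediated redox isomerisation of the allylic alcohol to the aldehyde may compete. The fallback moves the stereo-defining hydrogenation to the carboxylic acid oxidation level (carboxylate-directed, tiglic-acid class), sets out from 2 and returns at diol 4. TEMPO/PhI(OAc)2 in MeCN/H2O would give dienoic acid F7. Ru(OAc)2(BINAP)/H2 in MeOH, with the ligand antipode that delivers 2R, would give saturated acid F8. LiAlH4 would reduce the acid and cleave the acetate to give 4.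

3. Step 3. The saturated primary hydroxyl may be activated competitively, or the allylic sulfonium ion may ionise and scramble the Z-alkene. The fallback differentiates the two hydroxyls with a protecting group, sets out from hydroxy acetate 3 (isolated after the hydrogenation) and returns at enynol 8. TBSCl/imidazole would give silyl ether acetate F9, and K2CO3/MeOH the allylic alcohol F10. MsCl/Et3N then LiCl would give allylic chloride F11. Alkylation with lithiated 6 would give bis-silyl enyne F12, and TBAF would remove both silyl groups to give 8.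

**Further compounds**

F1 | step 15 | methyl (2E,4R,8Z,12E)-2-bromo-15-(furan-3-yl)-4,8,12-trimethylpentadeca-2,8,12-trienoate | C/C(=C/CC/C(C)=C/CCc1ccoc1)CCC[C@@H](C)/C=C(/Br)C(=O)OC
F2 | step 15 | (2E,4R,8Z,12E)-2-bromo-15-(furan-3-yl)-4,8,12-trimethylpentadeca-2,8,12-trien-1-ol | C/C(=C/CC/C(C)=C/CCc1ccoc1)CCC[C@@H](C)/C=C(/Br)CO
F3 | step 15 | (2E,4R,8Z,12E)-2-bromo-15-(furan-3-yl)-4,8,12-trimethylpentadeca-2,8,12-trienal | C/C(=C/CC/C(C)=C/CCc1ccoc1)CCC[C@@H](C)/C=C(/Br)C=O
F4 | step 15 | methyl 2-[(2E,4R,8Z,12E)-2-bromo-15-(furan-3-yl)-1-hydroxy-4,8,12-trimethylpentadeca-2,8,12-trien-1-yl]prop-2-enoate | C/C(=C/CC/C(C)=C/CCc1ccoc1)CCC[C@@H](C)/C=C(/Br)C(O)C(=C)C(=O)OC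
F5 | step 15 | 2-[(2E,4R,8Z,12E)-2-bromo-15-(furan-3-yl)-1-hydroxy-4,8,12-trimethylpentadeca-2,8,12-trien-1-yl]prop-2-enoic acid | C/C(=C/CC/C(C)=C/CCc1ccoc1)CCC[C@@H](C)/C=C(/Br)C(O)C(=C)C(=O)O
F6 | step 15 | (5E)-5-[(2R,6Z,10E)-13-(furan-3-yl)-2,6,10-trimethyltrideca-6,10-dien-1-ylidene]-4-hydroxy-3-methylideneoxolan-2-one | C/C(=C/CC/C(C)=C/CCc1ccoc1)CCC[C@@H](C)/C=C1\C(O)C(=C)C(=O)O1
F7 | step 2 | (2E,6Z)-8-acetoxy-2,6-dimethylocta-2,6-dienoic acid | CC(=O)OC/C=C(C)\CC/C=C(\C)C(=O)O
F8 | step 2 | (2R,6Z)-8-acetoxy-2,6-dimethyloct-6-enoic acid | CC(=O)OC/C=C(C)\CCC[C@@H](C)C(=O)O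
F9 | step 3 | (2Z,7R)-8-[(tert-butyldimethylsilyl)oxy]-3,7-dimethyloct-2-en-1-yl acetate | CC(=O)OC/C=C(C)\CCC[C@@H](C)CO[Si](C)(C)C(C)(C)C
F10 | step 3 | (2Z,7R)-8-[(tert-butyldimethylsilyl)oxy]-3,7-dimethyloct-2-en-1-ol | OC/C=C(C)\CCC[C@@H](C)CO[Si](C)(C)C(C)(C)C
F11 | step 3 | tert-butyl{[(2R,6Z)-8-chloro-2,6-dimethyloct-6-en-1-yl]oxy}dimethylsilane | ClC/C=C(C)\CCC[C@@H](C)CO[Si](C)(C)C(C)(C)C
F12 | step 3 | tert-butyl{[(2R,6Z)-2,6-dimethyl-11-(trimethylsilyl)undec-6-en-10-yn-1-yl]oxy}dimethylsilane | C[Si](C)(C)C#CCC/C=C(C)\CCC[C@@H](C)CO[Si](C)(C)C(C)(C)C
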